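**Retrosynthetic overview**

1. The strategy rests on the α-methylene-γ-butyrolactone O–C6–C7–C11(=C13H2)–C12(=O), cis-fused at C6/C7 to the ten-membered carbocycle C1–C10 and flanked by the enolisable C9 ketone, the C8 acyloin ester and the epoxide. It is closed last, without enolate chemistry, from the C6 hydroxyl, a C7 ethynyl group and CO (30 ⇐ TBS ether 29 ⇐ ethynyl carbinol 28; bonds C11–C12 and C12–O).
2. The ten-membered ring is formed first, at C4=C5, by ring-closing metathesis of diene 25 with the alkyne capped as C–SiMe3; the lactone is the second ring.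
3. C10–C1: boron anti-aldol of ethyl ketone 21 with 4-methylpent-4-enal, directed by the C8 acyloxy group, which is the epoxyangelate itself (acid 17 from angelic acid by Sharpless epoxidation).
4. C7–C8: closed-transition-state allenylzinc addition of propargylic mesylate 8 to (S)-2-(triethylsilyloxy)butanal. Such an addition gives the anti pair, which is the C7/C8 relationship of the target; the cis-lactone pair C6/C7 would be its syn pair, so C6 is set beforehand.
5. C6–C7 of 8: syn alkoxyallylboration of 3-(trimethylsilyl)propynal, then Mitsunobu inversion at C7.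

Key step: step 19

Remark: atoms are numbered C1 (CHOH), C2, C3, C4 (methyl C15), C5, C6 (lactone O), C7, C8 (ester O), C9 (C=O), C10 (methyl C14), C11 (=C13H2), C12 (lactone C=O); 3-(methoxymethoxy)prop-1-ene is taken as a purchasable ether (otherwise one step from allyl alcohol and MOMCl).

**Route**

Step 1
Reactants: 1 3-(methoxymethoxy)prop-1-ene; 2 3-(trimethylsilyl)prop-2-ynal
Product: 5 (3S,4S)-4-(methoxymethoxy)-1-(trimethylsilyl)hex-5-en-1-yn-3-ol, via (Z)-3-(methoxymethoxy)allyllithium 3 (not isolated), via (Z)-γ-(methoxymethoxy)allyl(diisopinocampheyl)borane 4 (not isolated)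
Conditions: s-BuLi, THF, −78 °C; (+)-Ipc2BOMe (from (−)-α-pinene); BF3·OEt2; then 2, −78 °C; HOCH2CH2NH2 work-up
Reagents that add atoms: none
Why: Brown asymmetric alkoxyallylboration, in which the chelated Z allyl anion 3 is carried as borane 4 to the re face of the aldehyde through a chair transition state, so that the Z geometry becomes the syn C6/C7 pair and the isopinocampheyl groups set C6 as S (C7 carbinol S).

Step 2
Reactants: 5 (3S,4S)-4-(methoxymethoxy)-1-(trimethylsilyl)hex-5-en-1-yn-3-ol
Product: 6 (3R,4S)-4-(methoxymethoxy)-1-(trimethylsilyl)hex-5-en-1-yn-3-yl benzoate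
Conditions: PhCO2H, PPh3, DIAD, THF, 0 °C → rt
Reagents that add atoms: benzoic acid, OC(=O)c1ccccc1
Why: Mitsunobu reaction, in which benzoate displaces the activated propargylic oxygen by SN2 and so inverts C7, turning the syn pair into the anti pair that the later SN2′/SE2′ sequence needs.

Step 3
Reactants: 6 (3R,4S)-4-(methoxymethoxy)-1-(trimethylsilyl)hex-5-en-1-yn-3-yl benzoate
Product: 7 (3R,4S)-4-(methoxymethoxy)-1-(trimethylsilyl)hex-5-en-1-yn-3-ol
Conditions: i-Bu2AlH, CH2Cl2, −78 °C; Rochelle salt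
Reagents that add atoms: none
Why: Reductive ester cleavage by an aluminium hydride at low temperature should free the C7 alcohol without the basic methanol that would strip the alkynylsilane, and leaves the acetal and the alkene alone.

Step 4
Reactants: 7 (3R,4S)-4-(methoxymethoxy)-1-(trimethylsilyl)hex-5-en-1-yn-3-ol
Product: 8 (3R,4S)-4-(methoxymethoxy)-1-(trimethylsilyl)hex-5-en-1-yn-3-yl methanesulfonate
Conditions: MsCl, Et3N, CH2Cl2, −78 → 0 °C (used crude)
Reagents that add atoms: methanesulfonyl chloride, CS(=O)(=O)Cl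
Why: O-sulfonylation of a secondary propargylic alcohol proceeds with retention at C7 and supplies the leaving group for the palladium step.

Step 5
Reactants: 9 methyl (S)-2-hydroxybutanoate
Product: 10 methyl (S)-2-(triethylsilyloxy)butanoate
Conditions: Et3SiCl, imidazole, CH2Cl2, 0 °C → rt
Reagents that add atoms: chlorotriethylsilane, CC[Si](Cl)(CC)CC
Why: Silyl ether formation on a secondary α-hydroxy ester under imidazole catalysis does not touch the stereocentre.

Step 6
Reactants: 10 methyl (S)-2-(triethylsilyloxy)butanoate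
Product: 11 (S)-2-(triethylsilyloxy)butanal
Conditions: i-Bu2AlH, CH2Cl2, −78 °C (used at once)
Reagents that add atoms: none
Why: Partial ester reduction stops at the aldehyde because the aluminium hemiacetal of an α-silyloxy ester is stable at −78 °C, and immediate use avoids epimerisation.

Step 7
Reactants: 8 (3R,4S)-4-(methoxymethoxy)-1-(trimethylsilyl)hex-5-en-1-yn-3-yl methanesulfonate; 11 (S)-2-(triethylsilyloxy)butanal
Product: 13 (3S,4R,5R,6S)-6-(methoxymethoxy)-3-(triethylsilyloxy)-5-[(trimethylsilyl)ethynyl]oct-7-en-4-ol, via allenyl(ethyl)zinc reagent 12 (not isolated)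
Conditions: Pd(OAc)2 (5 mol %), PPh3 (5 mol %), Et2Zn (3 equiv), THF, −78 → −20 °C
Reagents that add atoms: none
Why: Marshall propargylation, in which zerovalent palladium ionises the mesylate by anti SN2′ attack, zinc takes over the allenyl group with retention, and 12 adds through a closed SE2′ transition state, so that C7–C8 forms on the face opposite the departed mesylate (C7) with the anti C7/C8 relationship (C8), the Felkin–Anh preference of the (S)-α-silyloxy aldehyde being matched.

Step 8
Reactants: 14 angelic acid, (Z)-2-methylbut-2-enoic acid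
Product: 15 (Z)-2-methylbut-2-en-1-ol
Conditions: LiAlH4, Et2O, 0 °C
Reagents that add atoms: none
Why: Hydride reduction of the acid at 0 °C should give the allylic alcohol without isomerising the Z trisubstituted alkene.

Step 9
Reactants: 15 (Z)-2-methylbut-2-en-1-ol
Product: 16 [(2S,3R)-2,3-dimethyloxiran-2-yl]methanol
Conditions: Ti(OiPr)4 (10 mol %), L-(+)-diethyl tartrate (12 mol %), t-BuOOH, 4 Å MS, CH2Cl2, −20 °C
Reagents that add atoms: tert-butyl hydroperoxide, CC(C)(C)OO
Why: Sharpless asymmetric epoxidation, in which the titanium tartrate complex delivers oxygen to one face of the allylic alcohol (L-(+)-tartrate gives 2S,3R) and the syn addition keeps the two methyl groups trans.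

Step 10
Reactants: 16 [(2S,3R)-2,3-dimethyloxiran-2-yl]methanol
Product: 17 (2R,3R)-2,3-dimethyloxirane-2-carboxylic acid
Conditions: RuCl3·xH2O (2 mol %), NaIO4, CCl4/MeCN/H2O, rt
Reagents that add atoms: sodium periodate, [Na+].[O-]I(=O)(=O)=O; water, O
Why: Catalytic ruthenium tetroxide oxidation takes the primary epoxy alcohol to the acid without opening the epoxide, and C2 keeps its geometry while its descriptor changes from S to R.

Step 11
Reactants: 13 (3S,4R,5R,6S)-6-(methoxymethoxy)-3-(triethylsilyloxy)-5-[(trimethylsilyl)ethynyl]oct-7-en-4-ol; 17 (2R,3R)-2,3-dimethyloxirane-2-carboxylic acid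
Product: 19 (3S,4R,5S,6S)-6-(methoxymethoxy)-3-(triethylsilyloxy)-5-[(trimethylsilyl)ethynyl]oct-7-en-4-yl (2R,3R)-2,3-dimethyloxirane-2-carboxylate, via mixed 2,4,6-trichlorobenzoic anhydride 18 (not isolated)
Conditions: 2,4,6-Cl3C6H2COCl, Et3N, THF, rt; then 13, DMAP, toluene, rt → 40 °C
Reagents that add atoms: none
Why: Yamaguchi esterification, in which DMAP transfers the less hindered acyl group of 18 to the crowded C8 hydroxyl under conditions that leave the epoxide and all stereocentres alone.

Step 12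
Reactants: 19 (3S,4R,5S,6S)-6-(methoxymethoxy)-3-(triethylsilyloxy)-5-[(trimethylsilyl)ethynyl]oct-7-en-4-yl (2R,3R)-2,3-dimethyloxirane-2-carboxylate
Product: 20 (3S,4R,5S,6S)-3-hydroxy-6-(methoxymethoxy)-5-[(trimethylsilyl)ethynyl]oct-7-en-4-yl (2R,3R)-2,3-dimethyloxirane-2-carboxylate
Conditions: PPTS (cat.), MeOH/CH2Cl2, 0 °C
Reagents that add atoms: none
Why: Acid-catalysed methanolysis removes the secondary triethylsilyl ether selectively, since the methoxymethyl ether, the alkynylsilane and the glycidic ester are stable to PPTS and the acidic medium suppresses C8 → C9 acyl migration.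

Step 13
Reactants: 20 (3S,4R,5S,6S)-3-hydroxy-6-(methoxymethoxy)-5-[(trimethylsilyl)ethynyl]oct-7-en-4-yl (2R,3R)-2,3-dimethyloxirane-2-carboxylate
Product: 21 (4R,5S,6S)-6-(methoxymethoxy)-3-oxo-5-[(trimethylsilyl)ethynyl]oct-7-en-4-yl (2R,3R)-2,3-dimethyloxirane-2-carboxylate
Conditions: Dess–Martin periodinane, NaHCO3, CH2Cl2, 0 °C → rt
Reagents that add atoms: none
Why: Dess–Martin oxidation under buffered, non-basic conditions should give the α-acyloxy ethyl ketone without epimerising C8.

Step 14
Reactants: 21 (4R,5S,6S)-6-(methoxymethoxy)-3-oxo-5-[(trimethylsilyl)ethynyl]oct-7-en-4-yl (2R,3R)-2,3-dimethyloxirane-2-carboxylate; 22 4-methylpent-4-enal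
Product: 24 (3S,4S,5R,7S,8S)-8-hydroxy-3-(methoxymethoxy)-7,11-dimethyl-6-oxo-4-[(trimethylsilyl)ethynyl]dodeca-1,11-dien-5-yl (2R,3R)-2,3-dimethyloxirane-2-carboxylate, via dicyclohexylboron E-enolate 23 (not isolated)
Conditions: (c-C6H11)2BCl, Me2NEt, Et2O, −78 → 0 °C; 22, −78 → −20 °C; then MeOH, pH 7 buffer, H2O2, 0 °C
Reagents that add atoms: none
Why: Paterson-type boron anti-aldol, in which the ethyl side is enolised to E enolate 23 and the chair transition state (anti C10/C1) is entered on the enolate face fixed by the C8 acyloxy stereocentre (C8–H eclipsing the enolate, ester carbonyl turned toward the aldehyde), which should give 10S and 1S.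

Step 15
Reactants: 24 aldol adduct (C1 hydroxyl free)
Product: 25 (3S,4S,5R,7S,8S)-8-[(tert-butyldimethylsilyl)oxy]-3-(methoxymethoxy)-7,11-dimethyl-6-oxo-4-[(trimethylsilyl)ethynyl]dodeca-1,11-dien-5-yl (2R,3R)-2,3-dimethyloxirane-2-carboxylate
Conditions: TBSOTf, 2,6-lutidine, CH2Cl2, −78 °C
Reagents that add atoms: tert-butyldimethylsilyl trifluoromethanesulfonate, CC(C)(C)[Si](C)(C)OS(=O)(=O)C(F)(F)F
Why: Silylation of the only free hydroxyl with a silyl triflate and a hindered base at −78 °C is fast enough to outrun retro-aldol cleavage and leaves the acetal and the epoxide alone.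

Step 16
Reactants: 25 diene (C5 vinyl, C4 methallyl-type olefin)
Product: 26 (1S,6S,7S,8R,10S,4Z)-1-[(tert-butyldimethylsilyl)oxy]-6-(methoxymethoxy)-4,10-dimethyl-9-oxo-7-[(trimethylsilyl)ethynyl]cyclodec-4-en-8-yl (2R,3R)-2,3-dimethyloxirane-2-carboxylate (locants of the remark)
Conditions: second-generation Grubbs catalyst RuCl2(=CHPh)(H2IMes)(PCy3) (10 mol %), toluene (1 mM), 80 °C
Reagents that add atoms: none
Why: Ring-closing metathesis, in which the carbene forms at the monosubstituted C5 vinyl group and closes onto the 1,1-disubstituted C4 olefin with loss of ethylene, the silyl-capped alkyne being too hindered for enyne metathesis and the ten-membered ring expected to favour the less strained Z trisubstituted alkene.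

Step 17
Reactants: 26 ten-membered ring with C-silyl alkyne
Product: 27 (1S,6S,7S,8R,10S,4Z)-1-[(tert-butyldimethylsilyl)oxy]-7-ethynyl-6-(methoxymethoxy)-4,10-dimethyl-9-oxocyclodec-4-en-8-yl (2R,3R)-2,3-dimethyloxirane-2-carboxylate
Conditions: AgNO3 (0.2 equiv), acetone/H2O, rt
Reagents that add atoms: none
Why: Silver-catalysed protiodesilylation cleaves only the alkynyl C–Si bond through a silver acetylide that water protonates, under neutral conditions that spare the silyl ether, the acetal, the ester and the epoxide.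

Step 18
Reactants: 27 terminal alkyne with C6 methoxymethyl ether
Product: 28 (1S,6S,7S,8R,10S,4Z)-1-[(tert-butyldimethylsilyl)oxy]-7-ethynyl-6-hydroxy-4,10-dimethyl-9-oxocyclodec-4-en-8-yl (2R,3R)-2,3-dimethyloxirane-2-carboxylate
Conditions: Me3SiOTf, 2,2′-bipyridyl, CH2Cl2, 0 °C; then H2O
Reagents that add atoms: none
Why: Chemoselective acetal cleavage, in which the silyl triflate–bipyridyl pair turns the methoxymethyl ether into a pyridinium N,O-acetal that water hydrolyses, a mild method that spares silyl ethers and esters and should be too weakly acidic to open the electron-poor glycidic ester.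

Step 19
Reactants: 28 ethynyl carbinol (C6 hydroxyl and C7 ethynyl cis on the ten-membered ring)
Product: 29 C1 tert-butyldimethylsilyl ether of the target (cis-fused α-methylene-γ-butyrolactone)
Conditions: PdI2 (5 mol %), PBu3 (10 mol %), CO (7 atm), MeCN, 75 °C
Reagents that add atoms: carbon monoxide, [C-]#[O+]
Why: Divalent palladium carrying PBu3 takes up CO and the C6 hydroxyl to give an alkoxycarbonylpalladium iodide species with loss of HI, the tethered C11≡C13 bond inserts syn into the palladium–acyl bond with the acyl carbon going to the internal carbon C11, and HI protonolysis of the vinylpalladium species at C13 releases the exocyclic methylene and returns PdI2. The closest known reaction is the palladium-catalysed cyclocarbonylation of 2-ethynylcycloalkanols and other homopropargylic alcohols to fused α-methylene-γ-butyrolactones under these PdI2/PBu3/MeCN conditions. The lactone ring closes in the 5-exo-dig mode and forms C11–C12 and C12–O. No stereocentre is created, and the cis ring fusion follows from the cis C6–OH/C7–ethynyl pair fixed in steps 1, 2 and 7. The step needs carbonylation at C11 and not at C13 (no butenolide, no six-membered lactone) and no reaction elsewhere: delivery of the alkoxycarbonyl group from O6 enforces the regiochemistry, the neutral medium leaves the C9 ketone, the C8 acyloin ester and the epoxide alone, C1–OH is masked as its silyl ether, and because palladium stays divalent the allylic C6–O bond is not ionised.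

Step 20
Reactants: 29 C1 tert-butyldimethylsilyl ether of the target
Product: 30 target CNP0149149.1
Conditions: HF·pyridine, pyridine, THF, 0 °C → rt
Reagents that add atoms: none
Why: Buffered fluoride cleavage of the secondary silyl ether is mild enough for the α-methylene lactone, the acyloin ester, the epoxide and the β-hydroxy ketone that it releases.

**Compound list**

1 | 3-(methoxymethoxy)prop-1-ene (allyl methoxymethyl ether) | C=CCOCOC | starting material
2 | 3-(trimethylsilyl)prop-2-ynal | O=CC#C[Si](C)(C)C | starting material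
3 | (Z)-3-(methoxymethoxy)allyllithium (not isolated) | [Li]C/C=C\OCOC | intermediate
4 | (Z)-γ-(methoxymethoxy)allyl-bis[(1S,2R,3S,5S)-isopinocampheyl]borane (not isolated) | COCO/C=C\CB([C@H]1C[C@H]2C[C@@H]([C@@H]1C)C2(C)C)[C@H]1C[C@H]2C[C@@H]([C@@H]1C)C2(C)C | intermediate
5 | (3S,4S)-4-(methoxymethoxy)-1-(trimethylsilyl)hex-5-en-1-yn-3-ol | C=C[C@H](OCOC)[C@@H](O)C#C[Si](C)(C)C | intermediate
6 | (3R,4S)-4-(methoxymethoxy)-1-(trimethylsilyl)hex-5-en-1-yn-3-yl benzoate | C=C[C@H](OCOC)[C@H](OC(=O)c1ccccc1)C#C[Si](C)(C)C | intermediate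
7 | (3R,4S)-4-(methoxymethoxy)-1-(trimethylsilyl)hex-5-en-1-yn-3-ol | C=C[C@H](OCOC)[C@H](O)C#C[Si](C)(C)C | intermediate
8 | (3R,4S)-4-(methoxymethoxy)-1-(trimethylsilyl)hex-5-en-1-yn-3-yl methanesulfonate | C=C[C@H](OCOC)[C@H](OS(C)(=O)=O)C#C[Si](C)(C)C | intermediate
9 | methyl (S)-2-hydroxybutanoate | CC[C@H](O)C(=O)OC | starting material
10 | methyl (S)-2-(triethylsilyloxy)butanoate | CC[C@H](O[Si](CC)(CC)CC)C(=O)OC | intermediate
11 | (S)-2-(triethylsilyloxy)butanal | CC[C@H](O[Si](CC)(CC)CC)C=O | intermediate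
12 | (aR)-ethyl[(4S)-4-(methoxymethoxy)-1-(trimethylsilyl)hexa-1,2,5-trien-1-yl]zinc, zinc anti to the departed mesylate (not isolated) | C=C[C@H](OCOC)C=[C@@]=C([Zn]CC)[Si](C)(C)C | intermediate
13 | (3S,4R,5R,6S)-6-(methoxymethoxy)-3-(triethylsilyloxy)-5-[(trimethylsilyl)ethynyl]oct-7-en-4-ol | C=C[C@H](OCOC)[C@H](C#C[Si](C)(C)C)[C@@H](O)[C@@H](O[Si](CC)(CC)CC)CC | intermediate
14 | angelic acid, (Z)-2-methylbut-2-enoic acid | C/C=C(/C)C(=O)O | starting material
15 | (Z)-2-methylbut-2-en-1-ol | C/C=C(/C)CO | intermediate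
16 | [(2S,3R)-2,3-dimethyloxiran-2-yl]methanol | OC[C@]1(C)O[C@@H]1C | intermediate
17 | (2R,3R)-2,3-dimethyloxirane-2-carboxylic acid | OC(=O)[C@]1(C)O[C@@H]1C | intermediate
18 | (2R,3R)-2,3-dimethyloxirane-2-carboxylic 2,4,6-trichlorobenzoic anhydride (not isolated) | O=C(OC(=O)[C@]1(C)O[C@@H]1C)c1c(Cl)cc(Cl)cc1Cl | intermediate
19 | (3S,4R,5S,6S)-6-(methoxymethoxy)-3-(triethylsilyloxy)-5-[(trimethylsilyl)ethynyl]oct-7-en-4-yl (2R,3R)-2,3-dimethyloxirane-2-carboxylate | C=C[C@H](OCOC)[C@H](C#C[Si](C)(C)C)[C@@H](OC(=O)[C@]1(C)O[C@@H]1C)[C@@H](O[Si](CC)(CC)CC)CC | intermediate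
20 | (3S,4R,5S,6S)-3-hydroxy-6-(methoxymethoxy)-5-[(trimethylsilyl)ethynyl]oct-7-en-4-yl (2R,3R)-2,3-dimethyloxirane-2-carboxylate | C=C[C@H](OCOC)[C@H](C#C[Si](C)(C)C)[C@@H](OC(=O)[C@]1(C)O[C@@H]1C)[C@@H](O)CC | intermediate
21 | (4R,5S,6S)-6-(methoxymethoxy)-3-oxo-5-[(trimethylsilyl)ethynyl]oct-7-en-4-yl (2R,3R)-2,3-dimethyloxirane-2-carboxylate | C=C[C@H](OCOC)[C@H](C#C[Si](C)(C)C)[C@@H](OC(=O)[C@]1(C)O[C@@H]1C)C(=O)CC | intermediate
22 | 4-methylpent-4-enal | C=C(C)CCC=O | starting material
23 | dicyclohexylboron (E)-enolate of ketone 21, boron on O9, C9=C10 (not isolated) | C=C[C@H](OCOC)[C@H](C#C[Si](C)(C)C)[C@@H](OC(=O)[C@]1(C)O[C@@H]1C)/C(OB(C1CCCCC1)C1CCCCC1)=C\C | intermediate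
24 | (3S,4S,5R,7S,8S)-8-hydroxy-3-(methoxymethoxy)-7,11-dimethyl-6-oxo-4-[(trimethylsilyl)ethynyl]dodeca-1,11-dien-5-yl (2R,3R)-2,3-dimethyloxirane-2-carboxylate | C=C[C@H](OCOC)[C@H](C#C[Si](C)(C)C)[C@@H](OC(=O)[C@]1(C)O[C@@H]1C)C(=O)[C@@H](C)[C@@H](O)CCC(C)=C | intermediate
25 | (3S,4S,5R,7S,8S)-8-[(tert-butyldimethylsilyl)oxy]-3-(methoxymethoxy)-7,11-dimethyl-6-oxo-4-[(trimethylsilyl)ethynyl]dodeca-1,11-dien-5-yl (2R,3R)-2,3-dimethyloxirane-2-carboxylate | C=C[C@H](OCOC)[C@H](C#C[Si](C)(C)C)[C@@H](OC(=O)[C@]1(C)O[C@@H]1C)C(=O)[C@@H](C)[C@@H](O[Si](C)(C)C(C)(C)C)CCC(C)=C | intermediate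
26 | (1S,6S,7S,8R,10S,4Z)-1-[(tert-butyldimethylsilyl)oxy]-6-(methoxymethoxy)-4,10-dimethyl-9-oxo-7-[(trimethylsilyl)ethynyl]cyclodec-4-en-8-yl (2R,3R)-2,3-dimethyloxirane-2-carboxylate (locants of the remark) | COCO[C@H]1/C=C(/C)CC[C@H](O[Si](C)(C)C(C)(C)C)[C@H](C)C(=O)[C@H](OC(=O)[C@]2(C)O[C@@H]2C)[C@H]1C#C[Si](C)(C)C | intermediate
27 | (1S,6S,7S,8R,10S,4Z)-1-[(tert-butyldimethylsilyl)oxy]-7-ethynyl-6-(methoxymethoxy)-4,10-dimethyl-9-oxocyclodec-4-en-8-yl (2R,3R)-2,3-dimethyloxirane-2-carboxylate | COCO[C@H]1/C=C(/C)CC[C@H](O[Si](C)(C)C(C)(C)C)[C@H](C)C(=O)[C@H](OC(=O)[C@]2(C)O[C@@H]2C)[C@H]1C#C | intermediate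
28 | (1S,6S,7S,8R,10S,4Z)-1-[(tert-butyldimethylsilyl)oxy]-7-ethynyl-6-hydroxy-4,10-dimethyl-9-oxocyclodec-4-en-8-yl (2R,3R)-2,3-dimethyloxirane-2-carboxylate | O[C@H]1/C=C(/C)CC[C@H](O[Si](C)(C)C(C)(C)C)[C@H](C)C(=O)[C@H](OC(=O)[C@]2(C)O[C@@H]2C)[C@H]1C#C | intermediate
29 | C1 tert-butyldimethylsilyl ether of the target, (1S,6S,7S,8R,10S,4Z) | C=C1C(=O)O[C@H]2/C=C(/C)CC[C@H](O[Si](C)(C)C(C)(C)C)[C@H](C)C(=O)[C@H](OC(=O)[C@]3(C)O[C@@H]3C)[C@@H]12 | intermediate
30 | CNP0149149.1, (1S,6S,7S,8R,10S,4Z)-1-hydroxy-9-oxogermacra-4,11(13)-dien-12,6-olide 8-[(2R,3R)-2,3-dimethyloxirane-2-carboxylate] | C=C1C(=O)O[C@H]2/C=C(/C)CC[C@H](O)[C@H](C)C(=O)[C@H](OC(=O)[C@]3(C)O[C@@H]3C)[C@@H]12 | target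

**Step count and risks**

Total step count: 20. Longest linear sequence: 15 steps (steps 1–4, 7, 11–20).

Step 16 (ring-closing metathesis). What may go wrong: the carbene formed at the C5 vinyl group may be held back as a chelate by the C6 acetal and C8 ester oxygens and then react between molecules (dimers and oligomers through C5) faster than it closes the strained ten-membered ring onto the 1,1-disubstituted C4 olefin. The fallback is a relay ring-closing metathesis; it sets out from ketone 21 and comes back at 26. Geraniol is O-allylated (NaH, allyl bromide, THF) to geranyl allyl ether F1. The remote 6,7-olefin is epoxidised (mCPBA, CH2Cl2, −20 °C) to epoxide F2, and periodic acid (H5IO6, THF/H2O) cleaves it to (E)-6-(allyloxy)-4-methylhex-4-enal F3. Enolate 23 of ketone 21 adds to F3 under the conditions of step 14 to give relay aldol F4, and silylation as in step 15 gives relay diene F5. With the second-generation Hoveyda–Grubbs catalyst RuCl2(=CH-C6H4-2-OiPr)(H2IMes) in dilute toluene the carbene starts at the unhindered allyl ether, expels 2,5-dihydrofuran and so sits on C4, from where it closes onto the C5 vinyl group to give 26.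

Step 19 (cyclocarbonylation, key step). What may go wrong: the alkoxycarbonylpalladium species may fail to form or to insert in the crowded ring at 75 °C, so that the alkyne is consumed by oligomerisation or the product by phosphine addition to the methylene lactone. The fallback sets out from 28 and comes back at 29. Molybdenum-catalysed hydrostannation (Bu3SnH, Mo(CO)3(CNtBu)3, THF, 55 °C) places tin on the internal carbon C11 and gives 2-stannylalkene F6. Iododestannylation (I2, CH2Cl2, 0 °C) gives 2-iodoalkene F7. Pd(PPh3)4, CO (1 atm) and i-Pr2NEt in THF at 50 °C then close the lactone by oxidative addition into the C11–I bond, CO insertion and capture of the acylpalladium species by the C6 hydroxyl (the known carbonylative lactonisation of 3-halo homoallylic alcohols), giving 29.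

Step 7 (allenylzinc addition). What may go wrong: the C6 methoxymethoxy group may be lost by β-elimination from the propargyl/allenyl zinc species (1,4-elimination to a dienyne), or the anti preference may erode. The fallback sets out from alcohol 7 and comes back at 13. Methyl chloroformate and pyridine give propargylic methyl carbonate F8. CuOtBu (10 mol %), Xantphos and B2pin2 in THF (SN2′ borylation anti to the carbonate) give the configurationally stable allenyl pinacolboronate F9, which has no carbanionic carbon next to the C6 ether. Heating F9 with aldehyde 11 (toluene, 60 °C) goes through the same closed six-membered transition state and gives 13 after work-up.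

**Further compounds**

F1 | step 16 | geranyl allyl ether, (E)-1-(allyloxy)-3,7-dimethylocta-2,6-diene | CC(C)=CCC/C(C)=C/COCC=C
F2 | step 16 | racemic 6,7-epoxide of geranyl allyl ether | CC1(C)OC1CC/C(C)=C/COCC=C
F3 | step 16 | (E)-6-(allyloxy)-4-methylhex-4-enal | O=CCC/C(C)=C/COCC=C
F4 | step 16 | relay aldol, analogue of 24 with C4(CH3)=CH–CH2–O–allyl in place of C4(CH3)=CH2, (1S,6S,7S,8R,10S) | C=C[C@H](OCOC)[C@H](C#C[Si](C)(C)C)[C@@H](OC(=O)[C@]1(C)O[C@@H]1C)C(=O)[C@@H](C)[C@@H](O)CC/C(C)=C/COCC=C
F5 | step 16 | relay diene, C1 tert-butyldimethylsilyl ether of F4 | C=C[C@H](OCOC)[C@H](C#C[Si](C)(C)C)[C@@H](OC(=O)[C@]1(C)O[C@@H]1C)C(=O)[C@@H](C)[C@@H](O[Si](C)(C)C(C)(C)C)CC/C(C)=C/COCC=C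
F6 | step 19 | 2-stannylalkene, analogue of 28 with C7–C(SnBu3)=CH2 in place of C7–C≡CH | O[C@H]1/C=C(/C)CC[C@H](O[Si](C)(C)C(C)(C)C)[C@H](C)C(=O)[C@H](OC(=O)[C@]2(C)O[C@@H]2C)[C@H]1C(=C)[Sn](CCCC)(CCCC)CCCC
F7 | step 19 | 2-iodoalkene, analogue of 28 with C7–C(I)=CH2 in place of C7–C≡CH | O[C@H]1/C=C(/C)CC[C@H](O[Si](C)(C)C(C)(C)C)[C@H](C)C(=O)[C@H](OC(=O)[C@]2(C)O[C@@H]2C)[C@H]1C(I)=C
F8 | step 7 | (3R,4S)-4-(methoxymethoxy)-1-(trimethylsilyl)hex-5-en-1-yn-3-yl methyl carbonate | C=C[C@H](OCOC)[C@H](OC(=O)OC)C#C[Si](C)(C)C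
F9 | step 7 | (aS)-allenyl pinacolboronate, 2-[(4S)-4-(methoxymethoxy)-1-(trimethylsilyl)hexa-1,2,5-trien-1-yl]-4,4,5,5-tetramethyl-1,3,2-dioxaborolane, boron anti to the departed carbonate | C=C[C@H](OCOC)C=[C@@]=C(B1OC(C)(C)C(C)(C)O1)[Si](C)(C)C
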